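Exotimarin H is the O‑isovaleryl enol of an aryl 1,2‑diketone. The ketone carbon on C8 of the coumarin benzo ring and the adjacent enol‑ester carbon are both carbonyl‑type carbons, and the dione can enolise only toward the isopropyl CH. The route therefore rests on the bond between these two like‑polarised carbons. An NHC‑catalysed crossed acyloin condensation (umpolung of isobutyraldehyde) joins 8‑formyl‑7‑methoxycoumarin and isobutyraldehyde in one atom‑economical operation; the precursor of the key step is simply the two aldehydes. Oxidation to the dione and DMAP‑mediated O‑acylation with isovaleric anhydride then finish the synthesis.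

Key step: step 3

Remark: the target has no stereocentre and its tetrasubstituted C=C carries two identical methyl groups, so there is no enantiomer or alkene geometry to control. The one stereocentre that appears in 6 is racemic and is removed in step 4.

Step 1
Reactants: 1 umbelliferone (7-hydroxy-2H-chromen-2-one)
Product: 2 7-hydroxy-2-oxo-2H-chromene-8-carbaldehyde
Conditions: HMTA (2 equiv), TFA, 90 °C; then H2O, 60 °C
Reagents that add atoms: hexamethylenetetramine (C1N2CN3CN1CN(C2)C3); water (O)
Why: Duff ortho-formylation of the phenol, in which protonated hexamine aminomethylates C8, the most nucleophilic ring carbon (flanked by the C7 hydroxyl and the ring oxygen on C8a), and internal redox followed by hydrolysis should deliver the aldehyde.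

Step 2
Reactants: 2 7-hydroxy-2-oxo-2H-chromene-8-carbaldehyde
Product: 3 7-methoxy-2-oxo-2H-chromene-8-carbaldehyde
Conditions: MeI (1.5 equiv), K2CO3 (1.5 equiv), DMF, rt
Reagents that add atoms: iodomethane (CI)
Why: Williamson ether synthesis, in which the phenoxide is methylated by SN2 on MeI under conditions that should leave the lactone and the aldehyde untouched.

Step 3
Reactants: 3 7-methoxy-2-oxo-2H-chromene-8-carbaldehyde; 4 isobutyraldehyde (2-methylpropanal)
Product: 6 racemic 8-(1-hydroxy-3-methyl-2-oxobutyl)-7-methoxy-2H-chromen-2-one, via Breslow intermediate of isobutyraldehyde 5 (not isolated)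
Conditions: 4 (3 equiv), 2-(pentafluorophenyl)-6,7-dihydro-5H-pyrrolo[2,1-c][1,2,4]triazol-2-ium BF4 (10 mol%), Rb2CO3 (10 mol%), THF, rt, Ar
Reagents that add atoms: none
Why: The triazolium salt is deprotonated to the carbene, which adds to 4 and tautomerises to the Breslow enaminol 5, an acyl-anion equivalent; 5 attacks the formyl carbon on C8 of 3, and proton transfer with release of the carbene should give ketol 6, creating the bond between the future aryl-ketone carbon and the future enol-ester carbon. The closest known reaction type is the NHC-catalysed crossed acyloin (benzoin) condensation of aliphatic aldehydes with ortho-substituted benzaldehydes under electron-poor N-pentafluorophenyl triazolium catalysis. No ring is closed. The single new stereocentre (the carbinol carbon) is formed without control, which is harmless because step 4 oxidises it away. The step needs cross- over homo-coupling: the formyl group of 3 is flanked by the C7 methoxy group and the ring oxygen, so it is too hindered to form its own Breslow intermediate or to self-condense and can only act as acceptor, while 4 is used in excess so that its homo-acyloin merely consumes surplus reagent. The regiochemistry of the ketol does not matter, since either crossed ketol should give dione 7 on oxidation.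

Step 4
Reactants: 6 racemic 8-(1-hydroxy-3-methyl-2-oxobutyl)-7-methoxy-2H-chromen-2-one
Product: 7 1-(7-methoxy-2-oxo-2H-chromen-8-yl)-3-methylbutane-1,2-dione
Conditions: Dess–Martin periodinane (1.3 equiv), CH2Cl2, rt
Reagents that add atoms: none
Why: Dess–Martin oxidation of the secondary benzylic α-ketol to the 1,2-dione under neutral, non-aqueous conditions that should spare the coumarin lactone and the aryl ether; the racemic stereocentre is erased.

Step 5
Reactants: 7 1-(7-methoxy-2-oxo-2H-chromen-8-yl)-3-methylbutane-1,2-dione; 8 isovaleric anhydride (3-methylbutanoic anhydride)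
Product: 9 exotimarin H (1-(7-methoxy-2-oxo-2H-chromen-8-yl)-3-methyl-1-oxobut-2-en-2-yl 3-methylbutanoate)
Conditions: 8 (2 equiv), Et3N (3 equiv), DMAP (0.2 equiv), CH2Cl2, 0 °C → rt
Reagents that add atoms: none
Why: DMAP-catalysed enol esterification (O-acylation of an enolisable 1,2-dicarbonyl): the dione has a single enolisable C–H, the isopropyl methine acidified by the vicinal dicarbonyl, so only the enolate oxygen on the carbon next to the aryl ketone can form, and it should be acylated on oxygen and not at the hindered tertiary carbon.

Compound list
1 | umbelliferone (7-hydroxy-2H-chromen-2-one) | Oc1ccc2ccc(=O)oc2c1 | starting material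
2 | 7-hydroxy-2-oxo-2H-chromene-8-carbaldehyde | Oc1ccc2ccc(=O)oc2c1C=O | intermediate
3 | 7-methoxy-2-oxo-2H-chromene-8-carbaldehyde | COc1ccc2ccc(=O)oc2c1C=O | intermediate
4 | isobutyraldehyde (2-methylpropanal) | CC(C)C=O | starting material
5 | Breslow intermediate of isobutyraldehyde (enaminol bound to the 2-pentafluorophenyl-pyrrolotriazolylidene catalyst; not isolated; enol geometry undefined) | CC(C)C(O)=C1N(c2c(F)c(F)c(F)c(F)c2F)N=C2CCCN12 | intermediate
6 | racemic 8-(1-hydroxy-3-methyl-2-oxobutyl)-7-methoxy-2H-chromen-2-one | COc1ccc2ccc(=O)oc2c1C(O)C(=O)C(C)C | intermediate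
7 | 1-(7-methoxy-2-oxo-2H-chromen-8-yl)-3-methylbutane-1,2-dione | COc1ccc2ccc(=O)oc2c1C(=O)C(=O)C(C)C | intermediate
8 | isovaleric anhydride (3-methylbutanoic anhydride) | CC(C)CC(=O)OC(=O)CC(C)C | starting material
9 | exotimarin H | COc1ccc2ccc(=O)oc2c1C(=O)C(OC(=O)CC(C)C)=C(C)C | target

Total step count: 5
Longest linear sequence: 5 steps (1 → 2 → 3 → 6 → 7 → 9)

Steps most likely to fail

1. Step 3 (key step). The doubly ortho-substituted, electron-rich formyl group of 3 may be too poor an acceptor, so that the catalytic cycle stalls at the Breslow stage and homo-coupling of the aliphatic aldehyde takes over. The fallback sets out from 3 (with 4) and comes back at 6, replacing catalytic umpolung by a stoichiometric masked acyl anion (Corey–Seebach). Isobutyraldehyde 4 would be condensed with propane-1,3-dithiol (BF3·OEt2, CH2Cl2) to give 2-isopropyl-1,3-dithiane F1. F1 would be lithiated (n-BuLi, THF, −30 °C) and the anion added to 3 at −78 °C to give the racemic carbinol 8-[hydroxy(2-isopropyl-1,3-dithian-2-yl)methyl]-7-methoxy-2H-chromen-2-one F2. S-Methylative hydrolysis of the dithiane (MeI, CaCO3, aqueous MeCN, 40 °C) should then unmask the ketone and give 6.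

2. Step 5. Enolisation of the hindered isopropyl methine by the amine base may be slow or incomplete, so that the dione is recovered while the anhydride is consumed. The fallback sets out from 7 and comes back at 9, going through a silyl enol ether in place of direct acylation. Soft enolisation with TMSOTf/Et3N (CH2Cl2, 0 °C) should give 7-methoxy-8-[3-methyl-2-(trimethylsilyloxy)but-2-enoyl]-2H-chromen-2-one F3. Silicon-to-acyl exchange on oxygen with isovaleryl chloride and catalytic CuCl (DMF, rt) should then give 9.

3. Step 1. The Duff reaction may give low conversion together with formylation at C6 or double formylation, which would make purification difficult. The fallback sets out from 1 and comes back at 3, installing the formyl carbon by carbonylation of an aryl iodide. Iodination of 1 (I2, KI, aqueous NH3, rt) should give 7-hydroxy-8-iodo-2H-chromen-2-one F4. O-Methylation (MeI, K2CO3, DMF) should give 8-iodo-7-methoxy-2H-chromen-2-one F5. Palladium-catalysed reductive carbonylation (Pd(PPh3)2Cl2 cat., CO 1 atm, HCO2Na, DMF, 90 °C) should then give 3.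

Further compounds
F1 | step 3 | 2-isopropyl-1,3-dithiane | CC(C)C1SCCCS1
F2 | step 3 | racemic 8-[hydroxy(2-isopropyl-1,3-dithian-2-yl)methyl]-7-methoxy-2H-chromen-2-one | COc1ccc2ccc(=O)oc2c1C(O)C1(C(C)C)SCCCS1
F3 | step 5 | 7-methoxy-8-[3-methyl-2-(trimethylsilyloxy)but-2-enoyl]-2H-chromen-2-one | COc1ccc2ccc(=O)oc2c1C(=O)C(O[Si](C)(C)C)=C(C)C
F4 | step 1 | 7-hydroxy-8-iodo-2H-chromen-2-one | Oc1ccc2ccc(=O)oc2c1I
F5 | step 1 | 8-iodo-7-methoxy-2H-chromen-2-one | COc1ccc2ccc(=O)oc2c1I
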